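**Retrosynthetic overview**

1. The target is a cis-fused clerodane (ring A = C1–C5, C10; ring B = C5–C10). Ring A is closed last by acyl substitution at C2 (bond C2–C3), followed by oxidation of C3 to the diosphenol; the C7 oxygen is introduced through a C7 radical.
2. Ring B is disconnected at C6–C7 and C5–C10: a (4+2) union of isopropenyl methyl ketone (C3, C4, C5, C6, C18, C19) with a 2-silyloxy diene C7=C2–C1=C10.
3. Enabling feature: C7 and C10 lie 1,4 across ring B; C7 bears the acetoxy oxygen, C10 bears the enol unit C1=C2(OH) of ring A, and C9 is quaternary. A temporary bond C2–C7 therefore turns C7–C2–C1–C10–C9–C8 into a 4,4,5-trisubstituted cyclohex-2-enone (C2=O), whose cross-conjugated dienol ether is the diene, with C8–C9 as its saturated bridge.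
4. The temporary bond C2–C7 is cut afterwards by peroxyketal fragmentation: C2 becomes the ester that later acylates C3, and the C7 radical is captured by oxygen on the face needed for the acetate.
5. Ring order: temporary cyclohexenone (asymmetric Diels–Alder of tiglic aldehyde sets C8/C9; side chain and C13 by Wittig reaction from (R)-3-methylglutaric half ester) → ring B inside a bicyclo[2.2.2]octene (key step) → bicycle opened → ring A.

Key step: step 6

Numbering used throughout (clerodane): C18H2=C4, C3=O, C2–OH, C1, C10–H, C9 (C20 methyl; chain C11–C15 with C16 on C13), C8 (C17 methyl), C7 (OAc), C6, C5 (C19 methyl).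

Assumption: the (S,S) chromium–salen catalyst of step 3 is taken to give the (1S,6R) aldehyde; if the sense of induction is the opposite, the (R,R) catalyst is used.

**Route**

Step 1
Reactants: 1 methyl hydrogen (R)-3-methylglutarate
Product: 2 methyl (3S)-4-bromo-3-methylbutanoate
Conditions: HgO (red), Br2, CCl4, reflux, dark
Reagents that add atoms: bromine BrBr
Why: Cristol–Firth variant of the Hunsdiecker reaction replaces the free CO2H by Br through an acyl hypobromite radical chain without touching the ester or the stereocentre, whose descriptor changes from R to S only because the CIP priorities change.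

Step 2
Reactants: 2 methyl (3S)-4-bromo-3-methylbutanoate
Product: 3 [(2S)-4-methoxy-2-methyl-4-oxobutyl]triphenylphosphonium bromide
Conditions: PPh3, MeCN, reflux
Reagents that add atoms: triphenylphosphine c1ccc(cc1)P(c1ccccc1)c1ccccc1
Why: SN2 alkylation of PPh3 by the primary bromide (phosphonium salt formation); the neighbouring stereocentre is not involved.

Step 3
Reactants: 4 (E)-3-(tert-butyldimethylsilyloxy)-N,N-dimethylbuta-1,3-dien-1-amine; 5 (E)-2-methylbut-2-enal (tiglic aldehyde)
Product: 7 (1S,6R)-1,6-dimethyl-4-oxocyclohex-2-ene-1-carbaldehyde, via amino silyl enol ether cycloadduct 6 (not isolated)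
Conditions: [(S,S)-N,N′-bis(3,5-di-tert-butylsalicylidene)cyclohexane-1,2-diaminato]chromium hexafluoroantimonate (5 mol %), 4 Å MS, CH2Cl2, −40 °C → rt; then 1 M HCl, THF, 0 °C
Reagents that add atoms: none
Why: Catalytic enantioselective Diels–Alder reaction of a 1-amino-3-silyloxy diene with an α-substituted enal, in which the E geometry of the enal fixes the cis relation of the two methyl groups (C17 on C8, C20 on C9), the chiral Lewis acid fixes the absolute sense, and acid hydrolysis with β-elimination of dimethylamine unveils the enone.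

Step 4
Reactants: 3 [(2S)-4-methoxy-2-methyl-4-oxobutyl]triphenylphosphonium bromide; 7 (1S,6R)-1,6-dimethyl-4-oxocyclohex-2-ene-1-carbaldehyde
Product: 9 methyl (3S,4Z)-5-[(1R,6R)-1,6-dimethyl-4-oxocyclohex-2-en-1-yl]-3-methylpent-4-enoate, via phosphorus ylide 8 (not isolated)
Conditions: KN(SiMe3)2, THF, −78 °C; then 7, −78 → 0 °C
Reagents that add atoms: none
Why: Wittig olefination, in which the unstabilised ylide should attack the aldehyde far faster than the enone or the ester; the alkene geometry is of no consequence because the double bond is saturated in step 7.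

Step 5
Reactants: 9 methyl (3S,4Z)-5-[(1R,6R)-1,6-dimethyl-4-oxocyclohex-2-en-1-yl]-3-methylpent-4-enoate
Product: 10 methyl (3S,4Z)-5-[(1R,6R)-4-(tert-butyldimethylsilyloxy)-1,6-dimethylcyclohexa-2,4-dien-1-yl]-3-methylpent-4-enoate
Conditions: TBSOTf, Et3N, CH2Cl2, 0 °C
Reagents that add atoms: tert-butyldimethylsilyl triflate CC(C)(C)[Si](C)(C)OS(=O)(=O)C(F)(F)F
Why: Soft enolisation and O-silylation; because the γ carbon (C9) is quaternary only the α′ CH2 (C7) can be deprotonated, so the cross-conjugated 2-silyloxy diene C7=C2–C1=C10 should form as the only dienol ether.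

Step 6
Reactants: 10 methyl (3S,4Z)-5-[(1R,6R)-4-(tert-butyldimethylsilyloxy)-1,6-dimethylcyclohexa-2,4-dien-1-yl]-3-methylpent-4-enoate; 11 3-methylbut-3-en-2-one
Product: 12 silyl enol ether cycloadduct (5-acetyl-2-silyloxy-5,7,8-trimethylbicyclo[2.2.2]oct-2-ene carrying the pentenoate chain on C8)
Conditions: Tf2NH (10 mol %), 11 (3 equiv), CH2Cl2, −78 → −20 °C; Et3N quench
Reagents that add atoms: none
Why: Tf2NH desilylates a trace of 10 to give TBSNTf2, which activates enone 11; the electron-rich diene terminus C7 adds to the enone CH2 (C6) and the resulting silyl enol ether carbon C5 closes onto C10 of the ring oxocarbenium, which amounts to a strongly asynchronous Diels–Alder reaction (double Michael limit) that returns the silyl group to the C2 oxygen. The closest known reaction type is the Lewis-acid- or triflimide-catalysed Diels–Alder addition of hindered 2-silyloxy-1,3-cyclohexadienes to α-substituted enones, which gives bicyclo[2.2.2]octenes with vicinal quaternary centres. Ring B (C5–C6–C7–C8–C9–C10) closes by (4+2) cycloaddition, in the stepwise limit by a 6-exo-trig Michael closure, and the temporary ring C7–C2–C1–C10–C5–C6 closes in the same event. C7 and C10 are set by suprafacial attack on the diene face anti to the C8 methyl (and anti to the C9 methyl), and the quaternary C5 by the endo orientation of the acetyl group, syn to the silyloxy-alkene bridge, which also keeps the larger C5 substituent away from the C9 side chain. The step needs regioselectivity (C6 to C7, C5 to C10), which the donor oxygen on C2 and the acceptor carbonyl C4 enforce, π-facial selectivity, which the C8 stereocentre secures, and chemoselectivity over the side-chain alkene, which is unactivated.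

Step 7
Reactants: 12 silyl enol ether cycloadduct
Product: 13 silyl enol ether cycloadduct with saturated (3R)-pentanoate chain
Conditions: 2-nitrobenzenesulfonylhydrazide (excess), Et3N, CH2Cl2, rt
Reagents that add atoms: none
Why: Diimide reduction (concerted syn transfer of H2) saturates the 1,2-disubstituted side-chain alkene without double-bond migration, so C13 keeps its configuration, while the trisubstituted silyl enol ether, the ketone and the ester are inert.

Step 8
Reactants: 13 silyl enol ether cycloadduct with saturated chain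
Product: 15 isopropenyl bicyclo[2.2.2]octan-2-one (C2 ketone), via isopropenyl silyl enol ether 14 (not isolated)
Conditions: Ph3PCH3Br, KOtBu, THF, 0 °C → 50 °C; then 1 M HCl, THF, rt
Reagents that add atoms: methyltriphenylphosphonium bromide C[P+](c1ccccc1)(c1ccccc1)c1ccccc1.[Br-]
Why: Wittig methylenation of the C4 methyl ketone while the C2 carbonyl is still masked as its silyl enol ether, followed by acid hydrolysis of the enol ether; this differentiates the two carbonyl groups and leaves all stereocentres untouched.

Step 9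
Reactants: 15 isopropenyl bicyclo[2.2.2]octan-2-one
Product: 17 2,3-seco alkoxyamine diester (C7–O–N piperidine; C2 methyl ester), via methoxy hydroperoxide ketal 16 (not isolated)
Conditions: 50% aq. H2O2, MeOH, cat. camphorsulfonic acid, 0 °C → rt; then FeSO4·7H2O, TEMPO, MeOH, 0 °C → rt
Reagents that add atoms: hydrogen peroxide OO; methanol CO; TEMPO CC1(C)CCCC(C)(C)N1[O]
Why: Peroxyketalisation followed by reductive O–O cleavage with divalent iron gives an α-methoxy alkoxy radical whose β-scission breaks C2–C7 (secondary ring radical and methyl ester, not the primary C1 radical), and the C7 radical should be captured by TEMPO anti to the vicinal C8 methyl and to the syn-axial C5 and C9 substituents, which places the C7 oxygen trans to C17 as in the target (alkoxy-radical fragmentation of ketone-derived alkoxy hydroperoxides with radical trapping).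

Step 10
Reactants: 17 2,3-seco alkoxyamine diester
Product: 18 2,3-seco hydroxy diester (C7–OH)
Conditions: Zn dust, AcOH/THF/H2O, 50 °C
Reagents that add atoms: none
Why: Reductive N–O cleavage of the alkoxyamine by zinc in acetic acid; the C7–O bond is not touched, so the configuration is retained.

Step 11
Reactants: 18 2,3-seco hydroxy diester
Product: 19 2,3-seco acetoxy diester (C7–OAc)
Conditions: Ac2O, DMAP, pyridine, CH2Cl2, rt
Reagents that add atoms: acetic anhydride CC(=O)OC(C)=O
Why: DMAP-catalysed acylation of the equatorial secondary alcohol, with retention at C7.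

Step 12
Reactants: 19 2,3-seco acetoxy diester
Product: 20 2,3-seco allylic chloride (C4(=CH2)–CH2Cl on C5)
Conditions: Ca(OCl)2, solid CO2, CH2Cl2/H2O, 0 °C
Reagents that add atoms: calcium hypochlorite [Ca+2].[O-]Cl.[O-]Cl
Why: Ene-type allylic chlorination of the 1,1-disubstituted alkene by hypochlorous acid; the two ends of the isopropenyl group are equivalent after transposition, so a single 2-(chloromethyl)allyl product should result.

Step 13
Reactants: 20 2,3-seco allylic chloride
Product: 21 methyl 7-acetoxy-2-oxocleroda-4(18)-en-15-oate (5,10-cis)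
Conditions: SmI2 (2.2 equiv), THF, 0 °C, slow addition of 20 at high dilution; aq. NH4Cl
Reagents that add atoms: none
Why: Barbier-type intramolecular nucleophilic acyl substitution: the allylsamarium formed from the chloride adds to the C2 ester on the cis-disposed C10 arm through a six-membered closure (bond C2–C3, ring A), the samarium hemiketalate shields the new ketone until work-up, and the cis ring fusion is already fixed by C5 and C10.

Step 14
Reactants: 21 methyl 7-acetoxy-2-oxocleroda-4(18)-en-15-oate
Product: 23 CNP0180040.1 (target), via 2,3-diketone 22 (not isolated)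
Conditions: SeO2, 1,4-dioxane/H2O, 70 °C
Reagents that add atoms: selenium dioxide O=[Se]=O
Why: Riley oxidation at C3, the methylene that is both α to the C2 ketone and allylic to C4=C18, should give the 2,3-dione, which can enolise only towards C1 and so settles as the diosphenol conjugated with the exocyclic enone.

**Compound list**

1 | methyl hydrogen (R)-3-methylglutarate [(3R)-5-methoxy-3-methyl-5-oxopentanoic acid] | OC(=O)C[C@@H](C)CC(=O)OC | starting material
2 | methyl (3S)-4-bromo-3-methylbutanoate | BrC[C@@H](C)CC(=O)OC | intermediate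
3 | [(2S)-4-methoxy-2-methyl-4-oxobutyl]triphenylphosphonium bromide | COC(=O)C[C@H](C)C[P+](c1ccccc1)(c1ccccc1)c1ccccc1.[Br-] | intermediate
4 | (E)-3-(tert-butyldimethylsilyloxy)-N,N-dimethylbuta-1,3-dien-1-amine | CN(C)/C=C/C(=C)O[Si](C)(C)C(C)(C)C | starting material
5 | (E)-2-methylbut-2-enal (tiglic aldehyde) | C/C=C(\C)C=O | starting material
6 | (1S,2R,6R)-4-(tert-butyldimethylsilyloxy)-2-(dimethylamino)-1,6-dimethylcyclohex-3-ene-1-carbaldehyde (endo adduct, NMe2 cis to CHO, methyls cis) | CC(C)(C)[Si](C)(C)OC1=C[C@@H](N(C)C)[C@@](C)(C=O)[C@H](C)C1 | intermediate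
7 | (1S,6R)-1,6-dimethyl-4-oxocyclohex-2-ene-1-carbaldehyde (methyls cis) | O=C1C=C[C@@](C)(C=O)[C@H](C)C1 | intermediate
8 | methyl (3S)-3-methyl-4-(triphenyl-λ5-phosphanylidene)butanoate | COC(=O)C[C@H](C)C=P(c1ccccc1)(c1ccccc1)c1ccccc1 | intermediate
9 | methyl (3S,4Z)-5-[(1R,6R)-1,6-dimethyl-4-oxocyclohex-2-en-1-yl]-3-methylpent-4-enoate | O=C1C=C[C@@](C)(/C=C\[C@@H](C)CC(=O)OC)[C@H](C)C1 | intermediate
10 | methyl (3S,4Z)-5-[(1R,6R)-4-(tert-butyldimethylsilyloxy)-1,6-dimethylcyclohexa-2,4-dien-1-yl]-3-methylpent-4-enoate | CC(C)(C)[Si](C)(C)OC1=C[C@@H](C)[C@](C)(/C=C\[C@@H](C)CC(=O)OC)C=C1 | intermediate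
11 | 3-methylbut-3-en-2-one | CC(=O)C(C)=C | starting material
12 | methyl (3S,4Z)-5-[5-acetyl-2-(tert-butyldimethylsilyloxy)-5,7,8-trimethylbicyclo[2.2.2]oct-2-en-8-yl]-3-methylpent-4-enoate; acetyl, 7-methyl and 8-methyl all syn to the C2=C3 bridge, side chain syn to the C5–C6 bridge (clerodane: bridgeheads C7 and C10, bridges C2=C1, C8–C9, C6–C5) | CC(=O)[C@@]1(C)C[C@H]2C(O[Si](C)(C)C(C)(C)C)=C[C@@H]1[C@@](C)(/C=C\[C@@H](C)CC(=O)OC)[C@@H]2C | intermediate
13 | as 12 with the saturated (3R)-5-methoxy-3-methyl-5-oxopentyl chain on C8 of the bicycle | CC(=O)[C@@]1(C)C[C@H]2C(O[Si](C)(C)C(C)(C)C)=C[C@@H]1[C@@](C)(CC[C@@H](C)CC(=O)OC)[C@@H]2C | intermediate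
14 | as 13 with prop-1-en-2-yl in place of acetyl (silyl enol ether retained) | C=C(C)[C@@]1(C)C[C@H]2C(O[Si](C)(C)C(C)(C)C)=C[C@@H]1[C@@](C)(CC[C@@H](C)CC(=O)OC)[C@@H]2C | intermediate
15 | bicyclo[2.2.2]octan-2-one from 14 (C2 ketone, C1 methylene; isopropenyl syn to the ketone bridge; ring methyls syn to the ketone bridge) | C=C(C)[C@@]1(C)C[C@H]2C(=O)C[C@@H]1[C@@](C)(CC[C@@H](C)CC(=O)OC)[C@@H]2C | intermediate
16 | 2-hydroperoxy-2-methoxy ketal of 15 (either configuration at the ketal carbon) | C=C(C)[C@@]1(C)C[C@H]2C(OC)(OO)C[C@@H]1[C@@](C)(CC[C@@H](C)CC(=O)OC)[C@@H]2C | intermediate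
17 | 2,3-seco alkoxyamine diester: ring B cyclohexane with C5 methyl and isopropenyl, C7 O-(2,2,6,6-tetramethylpiperidin-1-yl), C8 methyl, C9 methyl and (3R)-5-methoxy-3-methyl-5-oxopentyl, C10 CH2CO2Me; C7–O cis to the C5 methyl and to the C9 chain, trans to the C8 and C9 methyls, the isopropenyl group and the C10 arm | C=C(C)[C@@]1(C)C[C@H](ON2C(C)(C)CCCC2(C)C)[C@@H](C)[C@](C)(CC[C@@H](C)CC(=O)OC)[C@H]1CC(=O)OC | intermediate
18 | 2,3-seco hydroxy diester (as 17 with C7–OH, same configuration) | C=C(C)[C@@]1(C)C[C@H](O)[C@@H](C)[C@](C)(CC[C@@H](C)CC(=O)OC)[C@H]1CC(=O)OC | intermediate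
19 | 2,3-seco acetoxy diester (as 18 with C7–OAc) | C=C(C)[C@@]1(C)C[C@H](OC(C)=O)[C@@H](C)[C@](C)(CC[C@@H](C)CC(=O)OC)[C@H]1CC(=O)OC | intermediate
20 | 2,3-seco allylic chloride (as 19 with 3-chloroprop-1-en-2-yl on C5) | C=C(CCl)[C@@]1(C)C[C@H](OC(C)=O)[C@@H](C)[C@](C)(CC[C@@H](C)CC(=O)OC)[C@H]1CC(=O)OC | intermediate
21 | methyl (3R)-5-[(1R,2S,3S,4aS,8aR)-3-acetoxy-1,2,4a-trimethyl-5-methylidene-7-oxodecahydronaphthalen-1-yl]-3-methylpentanoate (methyl 7-acetoxy-2-oxocleroda-4(18)-en-15-oate, cis-fused) | C=C1CC(=O)C[C@@H]2[C@@](C)(CC[C@@H](C)CC(=O)OC)[C@H](C)[C@@H](OC(C)=O)C[C@]12C | intermediate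
22 | methyl 7-acetoxy-2,3-dioxocleroda-4(18)-en-15-oate (diketone tautomer of the target) | C=C1C(=O)C(=O)C[C@@H]2[C@@](C)(CC[C@@H](C)CC(=O)OC)[C@H](C)[C@@H](OC(C)=O)C[C@]12C | intermediate
23 | CNP0180040.1: methyl (3R)-5-[(1R,2S,3S,4aS,8aR)-3-acetoxy-7-hydroxy-1,2,4a-trimethyl-5-methylidene-6-oxo-1,2,3,4,4a,5,6,8a-octahydronaphthalen-1-yl]-3-methylpentanoate | C=C1C(=O)C(O)=C[C@@H]2[C@@](C)(CC[C@@H](C)CC(=O)OC)[C@H](C)[C@@H](OC(C)=O)C[C@]12C | target

**Step count and risks**

Total step count: 14. Longest linear sequence: 13 steps (steps 1, 2 and 4 to 14, from 1). The cyclohexenone aldehyde 7 is made in 1 step (step 3, from 4 and 5) and joins in step 4.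

Steps most likely to fail:

- **Step 6.** The union may stall after the first C–C bond (C6–C7), because the second bond joins a fully substituted enol carbon to C10 next to the quaternary C9; endo or facial selectivity may also erode, or the enone may polymerise. Fallback: setting out from 10, a Diels–Alder reaction with the smaller and more reactive dienophile methacrolein (Me2AlCl, CH2Cl2, −78 °C) should give the endo aldehyde cycloadduct F1. Addition of MeMgBr at −78 °C, selective for the aldehyde over the ester, gives the secondary carbinol F2 as a mixture at the new carbinol centre, and Dess–Martin oxidation comes back to the route at 12.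

- **Step 9.** β-Scission may be unselective, or the C7 radical may be captured from the wrong face (or only partly from the right one). Fallback: setting out from 15, Baeyer–Villiger oxidation under alkene-tolerant conditions (bis(trimethylsilyl) peroxide, SnCl4, trans-cyclohexane-1,2-diamine, CH2Cl2) should give, by bridgehead migration with retention, the bridged lactone F3. Methanolysis (K2CO3, MeOH) opens it to the C7-epimeric hydroxy diester F4, and Dess–Martin oxidation gives the C7 ketone F5. An electron-transfer reduction under thermodynamic control (SmI2, H2O, Et3N, THF) should then deliver the more stable equatorial alcohol, which is 18, where the route is rejoined.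

- **Step 13.** The allylic chloride may simply be reduced or dimerise, or the organosamarium may attack the acetate or the C15 ester instead of closing the ring. Fallback: setting out from 20, displacement with NaO2SPh in DMF gives the allylic sulfone F6. Deprotonation of its doubly activated CH2 with LiN(SiMe3)2 (2.2 equiv, THF, −78 → 0 °C) and Dieckmann-type acylation by the C2 ester gives the cyclic β-keto sulfone F7. Oxidative desulfonylation of its enolate (KN(SiMe3)2, then MoO5·pyridine·HMPA) gives the 2,3-diketone 22, where the route is rejoined and tautomerisation gives 23.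

**Further compounds**

F1 | step 6 | methyl (3S,4Z)-5-[2-(tert-butyldimethylsilyloxy)-5-formyl-5,7,8-trimethylbicyclo[2.2.2]oct-2-en-8-yl]-3-methylpent-4-enoate (formyl endo, configuration as 12) | O=C[C@@]1(C)C[C@H]2C(O[Si](C)(C)C(C)(C)C)=C[C@@H]1[C@@](C)(/C=C\[C@@H](C)CC(=O)OC)[C@@H]2C
F2 | step 6 | 1-hydroxyethyl analogue of 12 (both carbinol epimers) | CC(O)[C@@]1(C)C[C@H]2C(O[Si](C)(C)C(C)(C)C)=C[C@@H]1[C@@](C)(/C=C\[C@@H](C)CC(=O)OC)[C@@H]2C
F3 | step 9 | bridged seven-membered lactone (2-oxabicyclo[3.2.2]nonan-3-one; O on C7 cis to the C8 methyl, C2 carbonyl, C1 methylene) | C=C(C)[C@@]1(C)C[C@H]2OC(=O)C[C@@H]1[C@@](C)(CC[C@@H](C)CC(=O)OC)[C@@H]2C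
F4 | step 9 | C7 epimer of 18 (C7–OH cis to the C8 methyl) | C=C(C)[C@@]1(C)C[C@@H](O)[C@@H](C)[C@](C)(CC[C@@H](C)CC(=O)OC)[C@H]1CC(=O)OC
F5 | step 9 | 2,3-seco C7 ketone diester | C=C(C)[C@@]1(C)CC(=O)[C@@H](C)[C@](C)(CC[C@@H](C)CC(=O)OC)[C@H]1CC(=O)OC
F6 | step 13 | 2,3-seco allylic phenyl sulfone (as 20 with CH2SO2Ph) | C=C(CS(=O)(=O)c3ccccc3)[C@@]1(C)C[C@H](OC(C)=O)[C@@H](C)[C@](C)(CC[C@@H](C)CC(=O)OC)[C@H]1CC(=O)OC
F7 | step 13 | methyl 7-acetoxy-2-oxo-3-(phenylsulfonyl)cleroda-4(18)-en-15-oate (either configuration at C3) | C=C1C(S(=O)(=O)c3ccccc3)C(=O)C[C@@H]2[C@@](C)(CC[C@@H](C)CC(=O)OC)[C@H](C)[C@@H](OC(C)=O)C[C@]12C
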